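**Retrosynthetic overview** (locants as in the bicyclic target: C1 = CHMe, C4 = CH bearing the side chain, C4a/C8a = ring fusion, C5–H, C6–CO2Me, C7–OMe, C8–OH, C11 and C15 = side-chain CHMe, C16 = CH2OH)
1. 26 ⇐ 25 (loss of MOM and TBS) ⇐ 23 by OMe-directed lithiation/carboxylation at C6; the arene is bought (2-bromoisovanillin) and the cyclohexane ring is the only ring that is made.
2. 23 ⇐ 20: the C8a–C1 bond closes the carbocycle. Br/Li exchange at C8a, capture by the C1 boronic ester (seven-membered boronate 22), then an NBS-induced ring-contracting 1,2-shift of C1 from boron to C8a with retention: two nucleophilic carbons (aryl anion, alkylboron) are united by oxidation.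
3. Enabling feature: on the aromatic ring the C7 methoxy group is meta to C8a and ortho to the still unsubstituted C6–H, which is para to C8a, so Br+ enters at C6 and the positive charge appears at C8a; the C8 oxygen next to C8a marks the carbon that carries bromine in the commercial arene. For this reason CO2Me is placed on C6 only after ring closure.
4. 20 ⇐ 14 by three boronic ester homologations (CH2, CH2, then CHMe under (−)-sparteine control, which sets C1); 14 ⇐ 11 by asymmetric syn-hydroboration of the (E)-trisubstituted alkene (C4 and C11 in one step).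
5. 11 ⇐ 3 (from 1) + 8 by trans-selective B-alkyl Suzuki coupling of the 1,1-dibromoalkene, then methylation; 8 (C12–C16, C15 stereocentre) by Evans allylation.

Key step: step 12

Assumption: the facial sense of monoisopinocampheylborane in step 8 is taken from Brown's empirical rule for trans-disubstituted and trisubstituted alkenes (the reagent from (−)-α-pinene is expected to give 4S,11S). Abbreviations used in names: ArBr = 2-bromo-4-methoxy-3-(methoxymethoxy)phenyl, TBSO = tert-butyldimethylsilyloxy, Ipc = isopinocampheyl.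

**Step 1**
Reactants: 1 2-bromo-3-hydroxy-4-methoxybenzaldehyde (2-bromoisovanillin)
Product: 2 2-bromo-4-methoxy-3-(methoxymethoxy)benzaldehyde
Conditions: MOMCl, i-Pr2NEt, CH2Cl2, 0 °C → rt
Reagents that add atoms: chloromethyl methyl ether, COCCl
Why: O-alkylation of the phenol (MOM ether formation) under amine base should proceed without touching the aldehyde or the aryl bromide and gives a phenol protecting group that survives organolithium, boron and palladium chemistry.

**Step 2**
Reactants: 2 2-bromo-4-methoxy-3-(methoxymethoxy)benzaldehyde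
Product: 3 2-bromo-1-(2,2-dibromoethenyl)-4-methoxy-3-(methoxymethoxy)benzene
Conditions: CBr4, PPh3, Zn, CH2Cl2, 0 °C → rt
Reagents that add atoms: carbon tetrabromide, BrC(Br)(Br)Br
Why: Corey–Fuchs (Ramirez) dibromo-olefination, a Wittig-type reaction of Ph3P=CBr2 with the aryl aldehyde, should give the 1,1-dibromoalkene whose new carbon becomes C11.

**Step 3**
Reactants: 4 (R)-4-benzyl-3-propanoyl-1,3-oxazolidin-2-one
Product: 6 (R)-4-benzyl-3-[(2S)-2-methylpent-4-enoyl]-1,3-oxazolidin-2-one, via sodium (Z)-enolate 5 (not isolated)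
Conditions: NaHMDS, THF, −78 °C; allyl bromide, −78 → −40 °C
Reagents that add atoms: allyl bromide, C=CCBr
Why: Evans asymmetric alkylation, in which the chelated (Z)-enolate is allylated on the face opposite the benzyl group of the (R)-auxiliary, should set the future C15 stereocentre as (S).

**Step 4**
Reactants: 6 (R)-4-benzyl-3-[(2S)-2-methylpent-4-enoyl]-1,3-oxazolidin-2-one
Product: 7 (2S)-2-methylpent-4-en-1-ol
Conditions: LiBH4, MeOH (1 equiv), Et2O, 0 °C
Reagents that add atoms: none
Why: Reductive cleavage of the N-acyl oxazolidinone with lithium borohydride should give the primary alcohol without epimerisation and leave the terminal alkene untouched.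

**Step 5**
Reactants: 7 (2S)-2-methylpent-4-en-1-ol
Product: 8 tert-butyldimethyl{[(2S)-2-methylpent-4-en-1-yl]oxy}silane
Conditions: TBSCl, imidazole, CH2Cl2, rt
Reagents that add atoms: tert-butyldimethylsilyl chloride, CC(C)(C)[Si](C)(C)Cl
Why: Silylation of the primary alcohol gives an ether that tolerates the borane, organolithium and Grignard reagents used later and is removed together with the MOM group at the end.

**Step 6**
Reactants: 8 tert-butyldimethyl{[(2S)-2-methylpent-4-en-1-yl]oxy}silane; 3 2-bromo-1-(2,2-dibromoethenyl)-4-methoxy-3-(methoxymethoxy)benzene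
Product: 10 tert-butyl({(2S,6Z)-6-bromo-7-ArBr-2-methylhept-6-en-1-yl}oxy)dimethylsilane, via B-alkyl-9-BBN 9 (not isolated)
Conditions: 9-BBN, THF, rt; then 3, Pd(dppf)Cl2 (5 mol%), aq. K3PO4, THF/DMF, rt
Reagents that add atoms: none
Why: Anti-Markovnikov hydroboration followed by a trans-selective B-alkyl Suzuki–Miyaura coupling of the 1,1-dibromoalkene, in which oxidative addition takes the less hindered C–Br bond trans to the aryl group, should join C11 to C12 and leave the (Z)-bromoalkene and the hindered electron-rich aryl bromide intact.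

**Step 7**
Reactants: 10 tert-butyl({(2S,6Z)-6-bromo-7-ArBr-2-methylhept-6-en-1-yl}oxy)dimethylsilane
Product: 11 tert-butyl({(2S,6E)-7-ArBr-2,6-dimethylhept-6-en-1-yl}oxy)dimethylsilane
Conditions: MeMgBr, Fe(acac)3 (5 mol%), THF/NMP, 0 °C
Reagents that add atoms: methylmagnesium bromide, C[Mg]Br
Why: Iron-catalysed Kumada-type coupling of the alkenyl bromide with retention of double-bond geometry should give the (E)-trisubstituted alkene (methyl cis to the aryl group), while the aryl bromide is inert under iron catalysis.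

**Step 8**
Reactants: 11 tert-butyl({(2S,6E)-7-ArBr-2,6-dimethylhept-6-en-1-yl}oxy)dimethylsilane
Product: 14 2-[(1S,2S,6S)-1-ArBr-7-TBSO-2,6-dimethylheptyl]-4,4,5,5-tetramethyl-1,3,2-dioxaborolane, via alkyl(isopinocampheyl)borane 12 (not isolated), via diethyl boronate 13 (not isolated)
Conditions: IpcBH2 [from (−)-α-pinene], Et2O, −25 °C; CH3CHO (excess), 0 °C → rt; pinacol, rt
Reagents that add atoms: monoisopinocampheylborane from (−)-α-pinene, B[C@H]1C[C@H]2C[C@@H]([C@@H]1C)C2(C)C; pinacol, CC(C)(O)C(C)(C)O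
Why: Brown asymmetric hydroboration places boron on the less substituted benzylic C4 and hydrogen on C11 in a syn addition, so the (E)-geometry fixes the C4/C11 relative configuration and the chiral borane selects the face (4S,11S expected), after which acetaldehyde expels the Ipc group as α-pinene and pinacol gives the stable boronic ester.

**Step 9**
Reactants: 14 2-[(1S,2S,6S)-1-ArBr-7-TBSO-2,6-dimethylheptyl]-4,4,5,5-tetramethyl-1,3,2-dioxaborolane
Product: 16 2-[(2S,3S,7S)-2-ArBr-8-TBSO-3,7-dimethyloctyl]-4,4,5,5-tetramethyl-1,3,2-dioxaborolane, via lithium chloromethyl boronate complex 15 (not isolated)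
Conditions: ICH2Cl, n-BuLi (added last), Et2O, −78 °C → rt
Reagents that add atoms: chloroiodomethane, ClCI
Why: Matteson homologation with LiCH2Cl generated in situ (I/Li exchange is faster than attack of n-BuLi on the aryl bromide in ether) forms the ate complex, and the 1,2-metallate shift of the benzylic carbon with retention inserts C3 without touching the C4 stereocentre.

**Step 10**
Reactants: 16 2-[(2S,3S,7S)-2-ArBr-8-TBSO-3,7-dimethyloctyl]-4,4,5,5-tetramethyl-1,3,2-dioxaborolane
Product: 18 2-[(3S,4S,8S)-3-ArBr-9-TBSO-4,8-dimethylnonyl]-4,4,5,5-tetramethyl-1,3,2-dioxaborolane, via lithium chloromethyl boronate complex 17 (not isolated)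
Conditions: ICH2Cl, n-BuLi (added last), Et2O, −78 °C → rt
Reagents that add atoms: chloroiodomethane, ClCI
Why: A second Matteson homologation of the now primary boronic ester inserts C2 by the same ate-complex/1,2-shift sequence.

**Step 11**
Reactants: 18 2-[(3S,4S,8S)-3-ArBr-9-TBSO-4,8-dimethylnonyl]-4,4,5,5-tetramethyl-1,3,2-dioxaborolane
Product: 20 2-[(2R,5S,6S,10S)-5-ArBr-11-TBSO-6,10-dimethylundecan-2-yl]-4,4,5,5-tetramethyl-1,3,2-dioxaborolane, via lithium boronate complex 19 (not isolated)
Conditions: ethyl 2,4,6-triisopropylbenzoate, s-BuLi, (−)-sparteine, Et2O, −78 °C; then 18, −78 °C → 35 °C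
Reagents that add atoms: ethyl 2,4,6-triisopropylbenzoate, CCOC(=O)c1c(C(C)C)cc(C(C)C)cc1C(C)C
Why: Lithiation–borylation (Hoppe–Aggarwal homologation): the (−)-sparteine-controlled (S)-lithiated benzoate is borylated with retention and the primary alkyl group then migrates with inversion and loss of the benzoate, which should set the C1 stereocentre as the (R)-boronic ester under reagent control.

**Step 12**
Reactants: 20 2-[(2R,5S,6S,10S)-5-ArBr-11-TBSO-6,10-dimethylundecan-2-yl]-4,4,5,5-tetramethyl-1,3,2-dioxaborolane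
Product: 23 (1R,4S)-4-[(2S,6S)-7-TBSO-6-methylheptan-2-yl]-7-methoxy-8-(methoxymethoxy)-1-methyl-1,2,3,4-tetrahydronaphthalene (target locants), via aryllithium 21 (not isolated), via cyclic lithium boronate complex 22 (not isolated)
Conditions: t-BuLi (2.1 equiv), THF (0.02 M), −100 → −78 °C; then NBS (1.2 equiv), THF/MeOH, −78 °C → rt
Reagents that add atoms: none
Why: Proposed new method: Br/Li exchange at C8a (expected to outrun addition of t-BuLi to the hindered secondary B(pin)) gives aryllithium 21, which is trapped at once by the tethered boronic ester as the seven-membered aryl(alkyl)boronate complex 22; NBS then brominates C6 (para to the borate-bearing C8a and ortho to the C7 methoxy group), the cyclohexadienyl cation centred on C8a triggers 1,2-migration of C1 from boron to C8a, and loss of bromide from C6 and of the boryl group from C8a restores the arene. The closest known reaction is the enantiospecific NBS-mediated sp2–sp3 coupling of secondary boronic esters with lithiated electron-rich arenes that carry a donor meta to boron, and the ring-contracting variant is modelled on electrophile-induced ring contractions of cyclic alkenylboronate complexes. The six-membered carbocycle is closed by a ring-contractive 1,2-metallate shift (seven-membered borate ring to six-membered carbocycle with exocyclic boron), formally a 6-exo closure onto C8a. C1 migrates with retention, so the (R) configuration set in step 11 is transferred unchanged and the 1,4-trans relation to C4 does not depend on substrate control. The step needs closure at C8a and not C5 (secured by the bromine of 2-bromoisovanillin), attack of Br+ at C6 and not at C8a (ipso) or C5 (secured by the combined para-borate and ortho-methoxy activation of C6 at low temperature), and migration of carbon and not oxygen (the pinacolate oxygens do not migrate).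

**Step 13**
Reactants: 23 (1R,4S)-4-[(2S,6S)-7-TBSO-6-methylheptan-2-yl]-7-methoxy-8-(methoxymethoxy)-1-methyl-1,2,3,4-tetrahydronaphthalene
Product: 25 methyl (5R,8S)-8-[(2S,6S)-7-TBSO-6-methylheptan-2-yl]-3-methoxy-4-(methoxymethoxy)-5-methyl-5,6,7,8-tetrahydronaphthalene-2-carboxylate, via C6 aryllithium 24 (not isolated)
Conditions: s-BuLi, TMEDA, THF, −78 → −40 °C; then ClCO2Me (excess, inverse addition), −78 °C → rt
Reagents that add atoms: methyl chloroformate, COC(=O)Cl
Why: Directed ortho-metalation: C6–H is the only aromatic C–H ortho to an oxygen substituent (the C7 methoxy group), so lithiation there and acylation with methyl chloroformate should install the ester, the tertiary benzylic C–H bonds being much less acidic kinetically.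

**Step 14**
Reactants: 25 methyl (5R,8S)-8-[(2S,6S)-7-TBSO-6-methylheptan-2-yl]-3-methoxy-4-(methoxymethoxy)-5-methyl-5,6,7,8-tetrahydronaphthalene-2-carboxylate
Product: 26 methyl (5R,8S)-4-hydroxy-8-[(2S,6S)-7-hydroxy-6-methylheptan-2-yl]-3-methoxy-5-methyl-5,6,7,8-tetrahydronaphthalene-2-carboxylate (CNP0398293.1)
Conditions: HCl (3 M aq.), MeOH, 45 °C
Reagents that add atoms: none
Why: Acid-catalysed methanolysis cleaves the MOM acetal and the primary TBS ether in one operation, while the methyl ester (in methanol) and the four stereocentres, none of which is acid-labile, should be unaffected.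

**Compound list**
1 | 2-bromo-3-hydroxy-4-methoxybenzaldehyde (2-bromoisovanillin) | O=Cc1ccc(OC)c(O)c1Br | starting material
2 | 2-bromo-4-methoxy-3-(methoxymethoxy)benzaldehyde | O=Cc1ccc(OC)c(OCOC)c1Br | intermediate
3 | 2-bromo-1-(2,2-dibromoethenyl)-4-methoxy-3-(methoxymethoxy)benzene | BrC(Br)=Cc1ccc(OC)c(OCOC)c1Br | intermediate
4 | (R)-4-benzyl-3-propanoyl-1,3-oxazolidin-2-one | CCC(=O)N1[C@H](Cc2ccccc2)COC1=O | starting material
5 | sodium (Z)-enolate of 4 | C/C=C(\[O-])N1[C@H](Cc2ccccc2)COC1=O.[Na+] | intermediate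
6 | (R)-4-benzyl-3-[(2S)-2-methylpent-4-enoyl]-1,3-oxazolidin-2-one | C=CC[C@H](C)C(=O)N1[C@H](Cc2ccccc2)COC1=O | intermediate
7 | (2S)-2-methylpent-4-en-1-ol | C=CC[C@H](C)CO | intermediate
8 | tert-butyldimethyl{[(2S)-2-methylpent-4-en-1-yl]oxy}silane | C=CC[C@H](C)CO[Si](C)(C)C(C)(C)C | intermediate
9 | 9-[(4S)-5-TBSO-4-methylpentyl]-9-borabicyclo[3.3.1]nonane | CC(C)(C)[Si](C)(C)OC[C@@H](C)CCCB1C2CCCC1CCC2 | intermediate
10 | tert-butyl({(2S,6Z)-6-bromo-7-ArBr-2-methylhept-6-en-1-yl}oxy)dimethylsilane | COCOc1c(OC)ccc(/C=C(\Br)CCC[C@H](C)CO[Si](C)(C)C(C)(C)C)c1Br | intermediate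
11 | tert-butyl({(2S,6E)-7-ArBr-2,6-dimethylhept-6-en-1-yl}oxy)dimethylsilane | COCOc1c(OC)ccc(/C=C(\C)CCC[C@H](C)CO[Si](C)(C)C(C)(C)C)c1Br | intermediate
12 | [(1S,2S,6S)-1-ArBr-7-TBSO-2,6-dimethylheptyl](isopinocampheyl)borane, Ipc from (−)-α-pinene | COCOc1c(OC)ccc([C@@H](B[C@H]2C[C@H]3C[C@@H]([C@@H]2C)C3(C)C)[C@@H](C)CCC[C@H](C)CO[Si](C)(C)C(C)(C)C)c1Br | intermediate
13 | diethyl [(1S,2S,6S)-1-ArBr-7-TBSO-2,6-dimethylheptyl]boronate | COCOc1c(OC)ccc([C@@H](B(OCC)OCC)[C@@H](C)CCC[C@H](C)CO[Si](C)(C)C(C)(C)C)c1Br | intermediate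
14 | 2-[(1S,2S,6S)-1-ArBr-7-TBSO-2,6-dimethylheptyl]-4,4,5,5-tetramethyl-1,3,2-dioxaborolane | COCOc1c(OC)ccc([C@@H](B2OC(C)(C)C(C)(C)O2)[C@@H](C)CCC[C@H](C)CO[Si](C)(C)C(C)(C)C)c1Br | intermediate
15 | lithium (chloromethyl)[(1S,2S,6S)-1-ArBr-7-TBSO-2,6-dimethylheptyl](pinacolato)borate | COCOc1c(OC)ccc([C@@H]([B-]2(CCl)OC(C)(C)C(C)(C)O2)[C@@H](C)CCC[C@H](C)CO[Si](C)(C)C(C)(C)C)c1Br.[Li+] | intermediate
16 | 2-[(2S,3S,7S)-2-ArBr-8-TBSO-3,7-dimethyloctyl]-4,4,5,5-tetramethyl-1,3,2-dioxaborolane | COCOc1c(OC)ccc([C@@H](CB2OC(C)(C)C(C)(C)O2)[C@@H](C)CCC[C@H](C)CO[Si](C)(C)C(C)(C)C)c1Br | intermediate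
17 | lithium (chloromethyl)[(2S,3S,7S)-2-ArBr-8-TBSO-3,7-dimethyloctyl](pinacolato)borate | COCOc1c(OC)ccc([C@@H](C[B-]2(CCl)OC(C)(C)C(C)(C)O2)[C@@H](C)CCC[C@H](C)CO[Si](C)(C)C(C)(C)C)c1Br.[Li+] | intermediate
18 | 2-[(3S,4S,8S)-3-ArBr-9-TBSO-4,8-dimethylnonyl]-4,4,5,5-tetramethyl-1,3,2-dioxaborolane | COCOc1c(OC)ccc([C@@H](CCB2OC(C)(C)C(C)(C)O2)[C@@H](C)CCC[C@H](C)CO[Si](C)(C)C(C)(C)C)c1Br | intermediate
19 | lithium [(3S,4S,8S)-3-ArBr-9-TBSO-4,8-dimethylnonyl][(1S)-1-(2,4,6-triisopropylbenzoyloxy)ethyl](pinacolato)borate | COCOc1c(OC)ccc([C@@H](CC[B-]2(OC(C)(C)C(C)(C)O2)[C@@H](C)OC(=O)c2c(C(C)C)cc(C(C)C)cc2C(C)C)[C@@H](C)CCC[C@H](C)CO[Si](C)(C)C(C)(C)C)c1Br.[Li+] | intermediate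
20 | 2-[(2R,5S,6S,10S)-5-ArBr-11-TBSO-6,10-dimethylundecan-2-yl]-4,4,5,5-tetramethyl-1,3,2-dioxaborolane | COCOc1c(OC)ccc([C@@H](CC[C@@H](C)B2OC(C)(C)C(C)(C)O2)[C@@H](C)CCC[C@H](C)CO[Si](C)(C)C(C)(C)C)c1Br | intermediate
21 | aryllithium from 20 (Li in place of Br at C8a) | COCOc1c(OC)ccc([C@@H](CC[C@@H](C)B2OC(C)(C)C(C)(C)O2)[C@@H](C)CCC[C@H](C)CO[Si](C)(C)C(C)(C)C)c1[Li] | intermediate
22 | lithium spiro-boronate complex: boron bonded to C8a, to C1 (R) and to the pinacolate oxygens, seven-membered ring B–C1–C2–C3–C4–C4a–C8a | COCOc1c(OC)ccc2c1[B-]1(OC(C)(C)C(C)(C)O1)[C@H](C)CC[C@H]2[C@@H](C)CCC[C@H](C)CO[Si](C)(C)C(C)(C)C.[Li+] | intermediate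
23 | (1R,4S)-4-[(2S,6S)-7-TBSO-6-methylheptan-2-yl]-7-methoxy-8-(methoxymethoxy)-1-methyl-1,2,3,4-tetrahydronaphthalene (target locants) | COCOc1c(OC)ccc2c1[C@H](C)CC[C@H]2[C@@H](C)CCC[C@H](C)CO[Si](C)(C)C(C)(C)C | intermediate
24 | C6-lithio derivative of 23 | [Li]c1cc2c(c(OCOC)c1OC)[C@H](C)CC[C@H]2[C@@H](C)CCC[C@H](C)CO[Si](C)(C)C(C)(C)C | intermediate
25 | methyl (5R,8S)-8-[(2S,6S)-7-TBSO-6-methylheptan-2-yl]-3-methoxy-4-(methoxymethoxy)-5-methyl-5,6,7,8-tetrahydronaphthalene-2-carboxylate | COC(=O)c1cc2c(c(OCOC)c1OC)[C@H](C)CC[C@H]2[C@@H](C)CCC[C@H](C)CO[Si](C)(C)C(C)(C)C | intermediate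
26 | methyl (5R,8S)-4-hydroxy-8-[(2S,6S)-7-hydroxy-6-methylheptan-2-yl]-3-methoxy-5-methyl-5,6,7,8-tetrahydronaphthalene-2-carboxylate | COC(=O)c1cc2c(c(O)c1OC)[C@H](C)CC[C@H]2[C@@H](C)CCC[C@H](C)CO | target

**Totals**
Total step count: 14. Longest linear sequence: 12 steps (4 → 26; the arene branch from 1 is 11 steps).

**Steps most likely to fail**

Step 12 (Proposed new method). What may go wrong: t-BuLi may add to boron before bromine–lithium exchange, or NBS may attack complex 22 at the boron-bearing carbon (ipso-bromodeboronation) or at C5, so that C1 never migrates. The fallback sets out from 18 and returns at 23. Compound 18 is homologated as in step 11 but with (+)-sparteine, which should give the C1-epimeric boronic ester 2-[(2S,5S,6S,10S)-5-ArBr-11-TBSO-6,10-dimethylundecan-2-yl]-4,4,5,5-tetramethyl-1,3,2-dioxaborolane F1. Oxidation with retention (NaBO3·4H2O, THF/H2O) should give the secondary alcohol (2S,5S,6S,10S)-5-ArBr-11-TBSO-6,10-dimethylundecan-2-ol F2, and TsCl/pyridine/DMAP the tosylate (2S,5S,6S,10S)-5-ArBr-11-TBSO-6,10-dimethylundecan-2-yl 4-methylbenzenesulfonate F3. Bromine–lithium exchange (t-BuLi, THF, −78 °C), transmetalation (MgBr2·OEt2) and a copper-catalysed intramolecular SN2 substitution of the secondary tosylate (CuI, TMEDA, LiOMe, 0 °C; copper-catalysed Grignard/secondary tosylate coupling, inversion at C1) should close the same ring and give 23.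

Step 11. What may go wrong: bromine–lithium exchange between the lithiated benzoate (or residual s-BuLi) and the aryl bromide may compete with ate-complex formation, or the C1 configuration may be eroded by incomplete sparteine control. The fallback sets out from 18 and returns at 20. Zweifel olefination (vinylmagnesium bromide, THF/DMSO; I2; NaOMe/MeOH) converts the C–B bond of 18 into a vinyl group and should give the terminal alkene tert-butyl({(2S,6S,7S)-7-ArBr-2,6-dimethylundec-10-en-1-yl}oxy)dimethylsilane F4. A copper-catalysed, Markovnikov-selective enantioselective hydroboration of this aliphatic terminal alkene (CuCl, chiral bisphosphine, B2pin2, KOt-Bu, MeOH, THF) places the boryl group on C1 under catalyst control and should give 20.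

Step 13. What may go wrong: deprotonation at a benzylic position or at the MOM group, or low conversion of the hindered arene, instead of lithiation at C6. The fallback sets out from 23 and returns at 25. Iridium-catalysed C–H borylation ([Ir(OMe)(cod)]2, dtbpy, B2pin2, THF, 80 °C) should take the less hindered aromatic C–H (C6, next to the methoxy group, not C5 next to the branched C4) and give the aryl boronic ester 2-[(5R,8S)-8-[(2S,6S)-7-TBSO-6-methylheptan-2-yl]-3-methoxy-4-(methoxymethoxy)-5-methyl-5,6,7,8-tetrahydronaphthalen-2-yl]-4,4,5,5-tetramethyl-1,3,2-dioxaborolane F5. Palladium-catalysed oxidative methoxycarbonylation (Pd(OAc)2, PPh3, p-benzoquinone, CO, MeOH, rt) should then give 25.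

**Further compounds**
F1 | step 12 | 2-[(2S,5S,6S,10S)-5-ArBr-11-TBSO-6,10-dimethylundecan-2-yl]-4,4,5,5-tetramethyl-1,3,2-dioxaborolane | COCOc1c(OC)ccc([C@@H](CC[C@H](C)B2OC(C)(C)C(C)(C)O2)[C@@H](C)CCC[C@H](C)CO[Si](C)(C)C(C)(C)C)c1Br
F2 | step 12 | (2S,5S,6S,10S)-5-ArBr-11-TBSO-6,10-dimethylundecan-2-ol | COCOc1c(OC)ccc([C@@H](CC[C@H](C)O)[C@@H](C)CCC[C@H](C)CO[Si](C)(C)C(C)(C)C)c1Br
F3 | step 12 | (2S,5S,6S,10S)-5-ArBr-11-TBSO-6,10-dimethylundecan-2-yl 4-methylbenzenesulfonate | COCOc1c(OC)ccc([C@@H](CC[C@H](C)OS(=O)(=O)c2ccc(C)cc2)[C@@H](C)CCC[C@H](C)CO[Si](C)(C)C(C)(C)C)c1Br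
F4 | step 11 | tert-butyl({(2S,6S,7S)-7-ArBr-2,6-dimethylundec-10-en-1-yl}oxy)dimethylsilane | COCOc1c(OC)ccc([C@@H](CCC=C)[C@@H](C)CCC[C@H](C)CO[Si](C)(C)C(C)(C)C)c1Br
F5 | step 13 | 2-[(5R,8S)-8-[(2S,6S)-7-TBSO-6-methylheptan-2-yl]-3-methoxy-4-(methoxymethoxy)-5-methyl-5,6,7,8-tetrahydronaphthalen-2-yl]-4,4,5,5-tetramethyl-1,3,2-dioxaborolane | CC1(C)OB(OC1(C)C)c1cc2c(c(OCOC)c1OC)[C@H](C)CC[C@H]2[C@@H](C)CCC[C@H](C)CO[Si](C)(C)C(C)(C)C
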